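The easy step came first: I divided the reagent charge by the substrate charge. This flask holds 1.20 M of reagent on 2.0 M of substrate, less reagent than substrate, so reagent looked like the limiting reagent. With one reagent per target as the zero of the scale, this flask's ceiling stood at 60.0 % of the substrate.

| flask | substrate | reagent | capture agent | remark | time |
|---|---|---|---|---|---|
| north-west | 2 M | 1.2 M | 0.10 M | the very flask that is asked about, followed so far |  |
| south-west | 3 M | 1.2 M | 0.10 M | run made earlier |  |
| flask | 2.0 M | 1.20 M | 0.100 M |  | 40 h |

| run | time / h | target / % |
|---|---|---|
| north-west | 2.00 | 1.8 |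
| north-west | 4.00 | 6.2 |
| north-west | 10.0 | 13.7 |
| north-west | 25.0 | 23.4 |
| south-west | 1.33 | 0.2 |
| south-west | 3.00 | 1.7 |
| south-west | 4.00 | 3.5 |
| south-west | 6.00 | 6.7 |

(each reading ± 0.5 percentage points)

- theta: change nothing and wait 20 h more
- gamma: at 40 h take out 90 % of the target then present, then wait 20 h
- epsilon: at 40 h add reagent, 50.0 % of the amount charged, then wait 20 h

- target that was removed still counts
- additions bring no volume worth counting

- target, in percent of the substrate first charged, at 40 h
- what to do for the largest gain in target; "none" if nothing gains more than 2 percentage points (theta / gamma / epsilon / none)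
- target present, with what was taken out counted in, in percent of the substrate first charged, after gamma
- target present, with what was taken out counted in, in percent of the substrate first charged, after epsilon

I held that bench rule against the readings of this flask. Between 4.00 h and 10.0 h the target grew by 0.0250 M h⁻¹, but between 10.0 h and 25.0 h by 0.0129 M h⁻¹, about half as fast. I drew a straight line of rate against the target level at the middle of each interval, and it reached zero at a plateau of 27.8 %. That is a reading, with the scatter of 0.5 percentage points in every point. It is about half of the ceiling, and there the rule stopped working.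

So I replaced it with the reagent price of the target, the moles of reagent charged for each mole of target at the plateau: 2.16, about twice the one-for-one zero. The same curve put this flask at 26.2 % at 40 h, leaving a tail of 1.5 points, less than the margin. Theta and gamma add no reagent, so I gave them that tail. Epsilon buys 14 points at this price, more than the tail, and I chose epsilon.

The forecast read the same runs as “first order in substrate with product inhibition”. It gave 28.8 % (26.5 % to 31 %), 40 % after gamma (33 % to 47 %) and 37 % after epsilon (32 % to 41 %), and it chose gamma, so we parted on the choice.

    intermediate C → intermediate E (k = 0.00710 s⁻¹)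
    capture agent + intermediate D → trapped intermediate (k = 3.80 × 10⁻⁴ M⁻¹ s⁻¹)
    substrate ⇌ intermediate A (K = 0.500, k = 4.30 × 10⁻⁴ s⁻¹)
    substrate → decomposition product (k = 1.20 × 10⁻⁶ s⁻¹)
    reagent + intermediate A → intermediate B (k = 6.50 × 10⁻⁵ M⁻¹ s⁻¹)
    reagent + intermediate B ⇌ intermediate C (K = 7.20 M⁻¹, k = 3.90 × 10⁻⁴ M⁻¹ s⁻¹)
    intermediate E → target (k = 3.70 × 10⁻⁴ s⁻¹)
    reagent + intermediate A ⇌ intermediate D (K = 2.00 M⁻¹, k = 0.00170 M⁻¹ s⁻¹)

This flask stood at 25.3 %, and the best option was epsilon, which gained 13 points against 0.42 points for gamma and 0.42 points for theta. With what was taken out counted in, the target in this flask came to 25.7 % after gamma, and it came to 38.5 % after epsilon. The free reagent at 40.0 h was 0.783 % of its charge. My price had given 14 points for the added dose. The neighbour flask with 3.0 M of reagent, priced the same way, came to 69.4 % of the substrate, and at 40.0 h that neighbour flask held 66.0 %.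

All runs are simulated on assumed constants, noise included.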